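**Plan**

- Cembrane numbering is used: C1 carries the C15(=C17)–C16 lactone unit, the lactone oxygen is on C2, the epoxide spans C3–C4, the alkenes are C7=C8 and C11=C12, and the acetate is on C14.
- Cuts: (a) the ring bond C8–C9 of the 14-membered carbocycle, between the methyl-bearing alkene carbon C8 and the unfunctionalised CH2 C9, which is homoallylic to C11=C12. C8 can therefore be an (E)-iodoalkene and C9 the boron end of a hydroborated terminal diene C9=C10–C11=C12. (b) C1–C14, giving a 3-(bromomethyl)butenolide and a dienal. (c) The butenolide, back to a C2–C8 enal, methyl propiolate and formaldehyde.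
- Forward: C5–C8 iodoalkene, then the C2–C8 enal, then the ynoate (adds C1, C15, C16), the epoxide ring, the butenolide ring (adds C17), union with the C9–C14 dienal (exo-methylene lactone and C14 carbinol), the acetate, and last the 14-membered ring.
- Stereochemistry: C2 is set by catalytic asymmetric alkynylation. C3 and C4 are relayed from C2 by hydroxyl-directed epoxidation under allylic 1,3-strain. C1 and C14 are relayed together in one allylindium addition (butenolide face, chair transition state). Both E alkenes come from syn hydro- or carbometalation of alkynes.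
- The exo-methylene is stored as its dimethylamine adduct during hydroboration and coupling and is released in the last step.

Key step: step 15

Assumption (chemistry): the (S,S) enantiomer of ProPhenol is taken as the one that delivers the 4R carbinol in step 6; if the sense of induction is the opposite, the (R,R) ligand is used and nothing else changes.

**Route**

Step 1
Reactants: 1 pent-3-yn-1-ol
Product: 3 (E)-4-iodopent-3-en-1-ol, via alkenylzirconocene 2 (not isolated)
Conditions: Cp2Zr(H)Cl (2.5 equiv), THF, 0 to 40 °C; then I2, 0 °C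
Reagents that add atoms: iodine (II)
Why: Schwartz hydrozirconation adds Zr–H syn and, after equilibration with excess reagent, places zirconium on the less hindered methyl-bearing alkyne carbon, so iodinolysis with retention should give the E iodoalkene (hydrozirconation–iodination).

Step 2
Reactants: 3 (E)-4-iodopent-3-en-1-ol
Product: 4 (E)-2,5-diiodopent-2-ene
Conditions: I2, PPh3, imidazole, CH2Cl2, 0 °C to rt
Reagents that add atoms: iodine (II)
Why: Appel-type iodination converts the primary alcohol into the primary iodide without touching the iodoalkene.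

Step 3
Reactants: 4 (E)-2,5-diiodopent-2-ene
Product: 5 (E)-6-iodohept-5-en-1-yne
Conditions: LiC≡CH·H2NCH2CH2NH2, DMSO, 10 °C to rt
Reagents that add atoms: lithium acetylide ethylenediamine complex ([Li+].[C-]#C.NCCN)
Why: SN2 alkylation of the acetylide takes place only at the primary sp3 iodide, because the alkenyl iodide cannot undergo substitution and has no anti hydrogen for elimination.

Step 4
Reactants: 5 (E)-6-iodohept-5-en-1-yne
Product: 7 (2E,6E)-7-iodo-3-methylocta-2,6-dien-1-ol, via alkenylalane 6 (not isolated)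
Conditions: Me3Al (2.5 equiv), Cp2ZrCl2 (0.25 equiv), CH2Cl2, 0 °C to rt; then (CH2O)n, THF, 0 °C to rt; aqueous potassium sodium tartrate
Reagents that add atoms: trimethylaluminium (C[Al](C)C); formaldehyde as paraformaldehyde (C=O)
Why: Negishi zirconium-catalysed carboalumination adds methyl and aluminium syn across the terminal alkyne with aluminium at the terminus, and hydroxymethylation of the alkenylalane with retention should give the E trisubstituted allylic alcohol.

Step 5
Reactants: 7 (2E,6E)-7-iodo-3-methylocta-2,6-dien-1-ol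
Product: 8 (2E,6E)-7-iodo-3-methylocta-2,6-dienal
Conditions: MnO2, CH2Cl2, rt
Reagents that add atoms: none
Why: Allylic oxidation with MnO2 is selective for the allylic alcohol and should not isomerise the enal or affect the iodoalkene.

Step 6
Reactants: 8 (2E,6E)-7-iodo-3-methylocta-2,6-dienal; 9 methyl propiolate
Product: 10 methyl (4R,5E,9E)-4-hydroxy-10-iodo-6-methylundeca-5,9-dien-2-ynoate
Conditions: Me2Zn (3 equiv), (S,S)-ProPhenol (20 mol %), Ph3P=O (40 mol %), toluene, 0 to 4 °C
Reagents that add atoms: none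
Why: Catalytic asymmetric alkynylation of an α,β-unsaturated aldehyde by the zinc acetylide of methyl propiolate in the chiral dinuclear zinc–ProPhenol pocket should set the C2 carbinol (R descriptor at this stage) by catalyst control.

Step 7
Reactants: 10 methyl (4R,5E,9E)-4-hydroxy-10-iodo-6-methylundeca-5,9-dien-2-ynoate
Product: 11 methyl (4S)-4-hydroxy-4-[(2R,3R)-3-[(3E)-4-iodopent-3-en-1-yl]-3-methyloxiran-2-yl]but-2-ynoate
Conditions: mCPBA (1.2 equiv), NaHCO3, CH2Cl2, -20 to 0 °C
Reagents that add atoms: 3-chloroperoxybenzoic acid (OOC(=O)c1cccc(Cl)c1)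
Why: Hydroxyl-directed Prilezhaev epoxidation: the C4 methyl cis to the carbinol forces the carbinol hydrogen into the alkene plane (allylic 1,3-strain) and the hydrogen-bonded peracid is delivered to the face bearing the hydroxyl, which should give the threo epoxy alcohol (C3 and C4 from C2), while the iodoalkene and the ynoate are too electron-poor to react.

Step 8
Reactants: 11 methyl (4S)-4-hydroxy-4-[(2R,3R)-3-[(3E)-4-iodopent-3-en-1-yl]-3-methyloxiran-2-yl]but-2-ynoate
Product: 14 (5S)-3-(hydroxymethyl)-5-[(2R,3R)-3-[(3E)-4-iodopent-3-en-1-yl]-3-methyloxiran-2-yl]furan-2(5H)-one, via vinylalane 12 (not isolated), via hydroxy ester 13 (not isolated)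
Conditions: iBu2AlH (2.5 equiv), HMPA (4 equiv), THF, 0 °C; then CH2O (gas), 0 °C to rt; aqueous potassium sodium tartrate; PPTS (cat.), CH2Cl2, rt
Reagents that add atoms: formaldehyde (C=O)
Why: Conjugate syn hydroalumination of the ynoate by the HMPA-complexed aluminium hydride gives the α-aluminoacrylate with the carbinol carbon cis to the ester, its aldol-type capture by formaldehyde installs C17, and the cis γ-hydroxy ester should lactonise to the butenolide (hydroalumination–hydroxymethylation–lactonisation).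

Step 9
Reactants: 14 (5S)-3-(hydroxymethyl)-5-[(2R,3R)-3-[(3E)-4-iodopent-3-en-1-yl]-3-methyloxiran-2-yl]furan-2(5H)-one
Product: 15 (5S)-3-(bromomethyl)-5-[(2R,3R)-3-[(3E)-4-iodopent-3-en-1-yl]-3-methyloxiran-2-yl]furan-2(5H)-one
Conditions: CBr4, PPh3, 2,6-lutidine, CH2Cl2, 0 °C
Reagents that add atoms: carbon tetrabromide (BrC(Br)(Br)Br)
Why: Appel bromination of the primary allylic alcohol is neutral and should leave the epoxide and the epimerisable C2 centre untouched.

Step 10
Reactants: 16 but-3-yn-1-ol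
Product: 18 (3E)-3-methylhexa-3,5-dien-1-ol, via alkenylalane 17 (not isolated)
Conditions: Me3Al (3 equiv), Cp2ZrCl2 (0.25 equiv), CH2Cl2, 0 °C to rt; then vinyl bromide (1 M in THF), Pd(PPh3)4 (5 mol %), ZnCl2 (0.5 equiv), THF, rt
Reagents that add atoms: trimethylaluminium (C[Al](C)C); vinyl bromide (C=CBr)
Why: Negishi carboalumination sets the E trisubstituted alkene and the alkenylalane is cross-coupled in the same flask with vinyl bromide (palladium–zinc co-catalysed Negishi coupling) with retention to give the terminal diene.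

Step 11
Reactants: 18 (3E)-3-methylhexa-3,5-dien-1-ol
Product: 19 (3E)-3-methylhexa-3,5-dienal
Conditions: Dess–Martin periodinane, NaHCO3, CH2Cl2, 0 °C; crude aldehyde used at once
Reagents that add atoms: none
Why: Buffered Dess–Martin oxidation is mild enough to give the β,γ-unsaturated aldehyde without migration of the alkene into conjugation, provided the aldehyde is used immediately.

Step 12
Reactants: 15 (5S)-3-(bromomethyl)-5-[(2R,3R)-3-[(3E)-4-iodopent-3-en-1-yl]-3-methyloxiran-2-yl]furan-2(5H)-one; 19 (3E)-3-methylhexa-3,5-dienal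
Product: 20 (4R,5S)-4-[(1S,3E)-1-hydroxy-3-methylhexa-3,5-dien-1-yl]-5-[(2R,3R)-3-[(3E)-4-iodopent-3-en-1-yl]-3-methyloxiran-2-yl]-3-methylideneoxolan-2-one
Conditions: In powder (1.5 equiv), THF/H2O (1:1), rt
Reagents that add atoms: none
Why: Barbier allylation: the allylindium formed from the bromide attacks the aldehyde through its ring carbon C1 (SE2′, exo-methylene formed) on the butenolide face anti to the C2 substituent, and a Zimmerman–Traxler chair with the ring-fixed E-type geometry and the aldehyde chain equatorial should give the anti C1/C14 relationship, so C1 and C14 are set together from C2.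

Step 13
Reactants: 20 (4R,5S)-4-[(1S,3E)-1-hydroxy-3-methylhexa-3,5-dien-1-yl]-5-[(2R,3R)-3-[(3E)-4-iodopent-3-en-1-yl]-3-methyloxiran-2-yl]-3-methylideneoxolan-2-one
Product: 21 (1S,3E)-1-[(2S,3R)-2-[(2R,3R)-3-[(3E)-4-iodopent-3-en-1-yl]-3-methyloxiran-2-yl]-4-methylidene-5-oxooxolan-3-yl]-3-methylhexa-3,5-dien-1-yl acetate
Conditions: Ac2O, pyridine, DMAP (cat.), CH2Cl2, 0 °C
Reagents that add atoms: acetic anhydride (CC(=O)OC(C)=O)
Why: Acylation of the only free hydroxyl installs the C14 acetate of the target and at the same time blocks migration of the lactone acyl group from O2 to O14.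

Step 14
Reactants: 21 (1S,3E)-1-[(2S,3R)-2-[(2R,3R)-3-[(3E)-4-iodopent-3-en-1-yl]-3-methyloxiran-2-yl]-4-methylidene-5-oxooxolan-3-yl]-3-methylhexa-3,5-dien-1-yl acetate
Product: 22 (1S,3E)-1-[(2S,3R)-4-[(dimethylamino)methyl]-2-[(2R,3R)-3-[(3E)-4-iodopent-3-en-1-yl]-3-methyloxiran-2-yl]-5-oxooxolan-3-yl]-3-methylhexa-3,5-dien-1-yl acetate (both C15 epimers)
Conditions: Me2NH (2 M in THF, 1.5 equiv), THF, 0 °C
Reagents that add atoms: dimethylamine (CNC)
Why: Aza-Michael addition of the secondary amine to the exo-methylene lactone is fast and reversible on demand, and stores the Michael acceptor as a Mannich base that is inert to borane, base and palladium (the new C15 centre is lost again in step 16).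

Step 15
Reactants: 22 (1S,3E)-1-[(2S,3R)-4-[(dimethylamino)methyl]-2-[(2R,3R)-3-[(3E)-4-iodopent-3-en-1-yl]-3-methyloxiran-2-yl]-5-oxooxolan-3-yl]-3-methylhexa-3,5-dien-1-yl acetate
Product: 24 (1R,2S,3R,4R,7E,11E,14S)-14-acetoxy-17-(dimethylamino)-3,4-epoxycembra-7,11-dien-16,2-olide, via alkylborane 23 (not isolated)
Conditions: 9-BBN-H dimer (3 equiv B–H), THF, 0 °C to rt; then H2O; slow addition to Pd(dppf)Cl2 (20 mol %), AsPh3 (40 mol %), Cs2CO3, DMF/THF/H2O, 45 °C, final concentration 1 mM
Reagents that add atoms: none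
Why: 9-BBN adds anti-Markovnikov to the monosubstituted C9=C10 end of the diene to give the primary C9 borane; zerovalent palladium then inserts into the C8–I bond, base-assisted transmetalation transfers the primary alkyl group from boron, and reductive elimination forms C8–C9. This is an intramolecular B-alkyl Suzuki–Miyaura coupling, and the closest known type is the B-alkyl Suzuki macrocyclisation of terpenoid (E)-iodoalkenes. The only ring closed is the 14-membered carbocycle, by sp3–sp2 cross-coupling of the two chain ends in an endo sense, with C7=C8 ending inside the ring. No stereocentre is formed, and the E geometry of C7=C8 is that of the iodide, retained because oxidative addition and reductive elimination are stereospecific. The step needs site-selective hydroboration, ring closure over oligomerisation, and no β-hydride elimination; these are secured by the steric demand of 9-BBN (the trisubstituted alkenes, ester, acetate and epoxide are inert and the excess borane covers the amine), by slow addition at high dilution with the trans-lactone and trans-epoxide pre-bending the chain, and by the wide bite angle of dppf with AsPh3. The exo-methylene that could take up hydride or base is absent because it is stored as the amine adduct.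

Step 16
Reactants: 24 (1R,2S,3R,4R,7E,11E,14S)-14-acetoxy-17-(dimethylamino)-3,4-epoxycembra-7,11-dien-16,2-olide
Product: 26 (1R,2S,3R,4R,7E,11E,14S)-14-acetoxy-3,4-epoxycembra-7,11,15(17)-trien-16,2-olide, via ammonium iodide 25 (not isolated)
Conditions: MeI (excess), CH2Cl2/MeOH, rt; then NaHCO3 (aq.), rt
Reagents that add atoms: none
Why: Quaternisation of the Mannich base and mild base-induced β-elimination (Hofmann-type, E1cB through the lactone enolate) can only form the C15=C17 exo-methylene and should leave the acetate, epoxide and alkenes untouched.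

**Compound list**

1 | pent-3-yn-1-ol | CC#CCCO | starting material
2 | alkenylzirconocene: (E)-Cp2Zr(Cl)–C(CH3)=CH–CH2CH2–O–Zr(Cl)Cp2 | Cl[Zr](C1C=CC=C1)(C1C=CC=C1)/C(C)=C/CCO[Zr](Cl)(C1C=CC=C1)C1C=CC=C1 | intermediate
3 | (E)-4-iodopent-3-en-1-ol | OCC/C=C(C)/I | intermediate
4 | (E)-2,5-diiodopent-2-ene | ICC/C=C(C)/I | intermediate
5 | (E)-6-iodohept-5-en-1-yne | C#CCC/C=C(C)/I | intermediate
6 | alkenylalane: dimethyl[(1E,5E)-6-iodo-2-methylhepta-1,5-dien-1-yl]alane | C[Al](C)/C=C(\C)CC/C=C(C)/I | intermediate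
7 | (2E,6E)-7-iodo-3-methylocta-2,6-dien-1-ol | OC/C=C(\C)CC/C=C(C)/I | intermediate
8 | (2E,6E)-7-iodo-3-methylocta-2,6-dienal | O=C/C=C(\C)CC/C=C(C)/I | intermediate
9 | methyl propiolate | C#CC(=O)OC | starting material
10 | methyl (4R,5E,9E)-4-hydroxy-10-iodo-6-methylundeca-5,9-dien-2-ynoate | O[C@H](/C=C(\C)CC/C=C(C)/I)C#CC(=O)OC | intermediate
11 | methyl (4S)-4-hydroxy-4-[(2R,3R)-3-[(3E)-4-iodopent-3-en-1-yl]-3-methyloxiran-2-yl]but-2-ynoate | I/C(C)=C/CC[C@@]1(C)O[C@@H]1[C@@H](O)C#CC(=O)OC | intermediate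
12 | vinylalane: C2,O4-bis(diisobutylaluminium) derivative of the (Z)-but-2-enoate of 11 (carbinol carbon cis to the ester) | COC(=O)/C([Al](CC(C)C)CC(C)C)=C\[C@H](O[Al](CC(C)C)CC(C)C)[C@H]1O[C@]1(C)CC/C=C(C)/I | intermediate
13 | hydroxy ester: methyl (2Z,4S)-4-hydroxy-2-(hydroxymethyl)-4-[(2R,3R)-3-[(3E)-4-iodopent-3-en-1-yl]-3-methyloxiran-2-yl]but-2-enoate | COC(=O)/C(CO)=C\[C@H](O)[C@H]1O[C@]1(C)CC/C=C(C)/I | intermediate
14 | (5S)-3-(hydroxymethyl)-5-[(2R,3R)-3-[(3E)-4-iodopent-3-en-1-yl]-3-methyloxiran-2-yl]furan-2(5H)-one | OCC1=C[C@H](OC1=O)[C@H]2O[C@]2(C)CC/C=C(C)/I | intermediate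
15 | (5S)-3-(bromomethyl)-5-[(2R,3R)-3-[(3E)-4-iodopent-3-en-1-yl]-3-methyloxiran-2-yl]furan-2(5H)-one | BrCC1=C[C@H](OC1=O)[C@H]2O[C@]2(C)CC/C=C(C)/I | intermediate
16 | but-3-yn-1-ol | C#CCCO | starting material
17 | alkenylalane: dimethylaluminium alkoxide of (E)-4-(dimethylalumino)-3-methylbut-3-en-1-ol | C[Al](C)OCC/C(C)=C/[Al](C)C | intermediate
18 | (3E)-3-methylhexa-3,5-dien-1-ol | OCC/C(C)=C/C=C | intermediate
19 | (3E)-3-methylhexa-3,5-dienal | O=CC/C(C)=C/C=C | intermediate
20 | (4R,5S)-4-[(1S,3E)-1-hydroxy-3-methylhexa-3,5-dien-1-yl]-5-[(2R,3R)-3-[(3E)-4-iodopent-3-en-1-yl]-3-methyloxiran-2-yl]-3-methylideneoxolan-2-one | C=C1C(=O)O[C@H]([C@H]2O[C@]2(C)CC/C=C(C)/I)[C@H]1[C@@H](O)C/C(C)=C/C=C | intermediate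
21 | (1S,3E)-1-[(2S,3R)-2-[(2R,3R)-3-[(3E)-4-iodopent-3-en-1-yl]-3-methyloxiran-2-yl]-4-methylidene-5-oxooxolan-3-yl]-3-methylhexa-3,5-dien-1-yl acetate | C=C1C(=O)O[C@H]([C@H]2O[C@]2(C)CC/C=C(C)/I)[C@H]1[C@@H](OC(C)=O)C/C(C)=C/C=C | intermediate
22 | dimethylamine adduct of 21 at C17 (4-[(dimethylamino)methyl]oxolan-2-one; both C15 epimers) | CN(C)CC1C(=O)O[C@H]([C@H]2O[C@]2(C)CC/C=C(C)/I)[C@H]1[C@@H](OC(C)=O)C/C(C)=C/C=C | intermediate
23 | alkylborane: C9 (9-borabicyclo[3.3.1]nonan-9-yl) adduct of 22 | CN(C)CC1C(=O)O[C@H]([C@H]2O[C@]2(C)CC/C=C(C)/I)[C@H]1[C@@H](OC(C)=O)C/C(C)=C/CCB3C4CCCC3CCC4 | intermediate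
24 | (1R,2S,3R,4R,7E,11E,14S)-14-acetoxy-17-(dimethylamino)-3,4-epoxycembra-7,11-dien-16,2-olide (both C15 epimers) | CN(C)CC1C(=O)O[C@H]2[C@H]1[C@@H](OC(C)=O)C/C(C)=C/CC/C(C)=C/CC[C@@]1(C)O[C@H]21 | intermediate
25 | ammonium iodide: N-methyl trimethylammonium iodide of 24 | C[N+](C)(C)CC1C(=O)O[C@H]2[C@H]1[C@@H](OC(C)=O)C/C(C)=C/CC/C(C)=C/CC[C@@]1(C)O[C@H]21.[I-] | intermediate
26 | (1R,2S,3R,4R,7E,11E,14S)-14-acetoxy-3,4-epoxycembra-7,11,15(17)-trien-16,2-olide | C=C1C(=O)O[C@H]2[C@H]1[C@@H](OC(C)=O)C/C(C)=C/CC/C(C)=C/CC[C@@]1(C)O[C@H]21 | target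

**Step count and risks**

Total step count: 16. Longest linear sequence: 14 (steps 1 to 9 and 12 to 16).

Steps most likely to fail:

1. Step 15. The hydroboration may be slowed or misdirected because the amine binds the borane, and intermolecular coupling or protodeboronation may outrun ring closure. The fallback sets out from 21 and comes back at 26, closing the same C8–C9 bond by a Negishi coupling. Thiophenol with catalytic Et3N would mask the methylene as the phenylthiomethyl lactone F1. Hydroboration with 9-BBN to the alkylborane F2 and oxidation with Me3NO would give the primary C9 alcohol F3, which can be purified. I2, PPh3 and imidazole would give the primary iodide F4. Zinc insertion (Zn dust, LiCl, THF) into the alkyl C–I bond only would give the alkylzinc iodide F5. Slow addition of F5 to Pd2(dba)3 and SPhos at high dilution would give the macrocyclic sulfide F6. NaIO4 would give the sulfoxide F7, and heating in toluene would eliminate benzenesulfenic acid to give 26.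

2. Step 8. The aluminium hydride may open the epoxide or over-reduce the ester, or the Z geometry may erode through the allenolate so that lactonisation fails. The fallback sets out from 11 and comes back at 14. Z-selective semi-reduction of the ynoate with zinc activated by copper and silver (Zn(Cu/Ag), MeOH/H2O) would give the (Z)-hydroxy enoate F8, which lactonises to the butenolide F9. PhSeLi (THF, -78 °C) would add to C1 anti to the C2 substituent, and the lactone enolate would be trapped with gaseous CH2O to give the selenide F10. H2O2 would oxidise it to the selenoxide F11, whose syn elimination towards C15 restores the butenolide double bond and gives 14.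

3. Step 12. Simple or facial diastereocontrol at C14 may be lost through an open transition state in the aqueous medium. The fallback sets out from 15 and 19 and comes back at 21. The two C14 epimers would be separated after the allylation. The 14S alcohol 20 goes on as in step 13. The 14R epimer F12 would be converted into the same acetate 21 by a Mitsunobu reaction with acetic acid (PPh3, DIAD, AcOH), which installs the acetate with inversion at C14.

Further compounds
F1 | step 15 | thiophenol adduct of 21 at C17 (4-[(phenylsulfanyl)methyl]oxolan-2-one; both C15 epimers) | c1ccccc1SCC2C(=O)O[C@H]([C@H]3O[C@]3(C)CC/C=C(C)/I)[C@H]2[C@@H](OC(C)=O)C/C(C)=C/C=C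
F2 | step 15 | C9 (9-borabicyclo[3.3.1]nonan-9-yl) borane of F1 | c1ccccc1SCC2C(=O)O[C@H]([C@H]3O[C@]3(C)CC/C=C(C)/I)[C@H]2[C@@H](OC(C)=O)C/C(C)=C/CCB4C5CCCC4CCC5
F3 | step 15 | primary C9 alcohol from F2 | c1ccccc1SCC2C(=O)O[C@H]([C@H]3O[C@]3(C)CC/C=C(C)/I)[C@H]2[C@@H](OC(C)=O)C/C(C)=C/CCO
F4 | step 15 | primary C9 iodide from F3 | c1ccccc1SCC2C(=O)O[C@H]([C@H]3O[C@]3(C)CC/C=C(C)/I)[C@H]2[C@@H](OC(C)=O)C/C(C)=C/CCI
F5 | step 15 | C9 alkylzinc iodide from F4 | c1ccccc1SCC2C(=O)O[C@H]([C@H]3O[C@]3(C)CC/C=C(C)/I)[C@H]2[C@@H](OC(C)=O)C/C(C)=C/CC[Zn]I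
F6 | step 15 | (1R,2S,3R,4R,7E,11E,14S)-14-acetoxy-3,4-epoxy-17-(phenylsulfanyl)cembra-7,11-dien-16,2-olide | c1ccccc1SCC1C(=O)O[C@H]2[C@H]1[C@@H](OC(C)=O)C/C(C)=C/CC/C(C)=C/CC[C@@]1(C)O[C@H]21
F7 | step 15 | sulfoxide of F6 | O=S(c1ccccc1)CC1C(=O)O[C@H]2[C@H]1[C@@H](OC(C)=O)C/C(C)=C/CC/C(C)=C/CC[C@@]1(C)O[C@H]21
F8 | step 8 | methyl (2Z,4S)-4-hydroxy-4-[(2R,3R)-3-[(3E)-4-iodopent-3-en-1-yl]-3-methyloxiran-2-yl]but-2-enoate | COC(=O)/C=C\[C@H](O)[C@H]1O[C@]1(C)CC/C=C(C)/I
F9 | step 8 | (5S)-5-[(2R,3R)-3-[(3E)-4-iodopent-3-en-1-yl]-3-methyloxiran-2-yl]furan-2(5H)-one | O=C1C=C[C@H](O1)[C@H]2O[C@]2(C)CC/C=C(C)/I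
F10 | step 8 | (5R)-3-(hydroxymethyl)-5-[(2R,3R)-3-[(3E)-4-iodopent-3-en-1-yl]-3-methyloxiran-2-yl]-4-(phenylselanyl)oxolan-2-one | OCC1C([Se]c2ccccc2)[C@H](OC1=O)[C@H]3O[C@]3(C)CC/C=C(C)/I
F11 | step 8 | selenoxide of F10 | OCC1C([Se](=O)c2ccccc2)[C@H](OC1=O)[C@H]3O[C@]3(C)CC/C=C(C)/I
F12 | step 12 | C14 epimer of 20: (4R,5S)-4-[(1R,3E)-1-hydroxy-3-methylhexa-3,5-dien-1-yl]-5-[(2R,3R)-3-[(3E)-4-iodopent-3-en-1-yl]-3-methyloxiran-2-yl]-3-methylideneoxolan-2-one | C=C1C(=O)O[C@H]([C@H]2O[C@]2(C)CC/C=C(C)/I)[C@H]1[C@H](O)C/C(C)=C/C=C
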